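## The problem

- Target 19 is a flavone in which ring A carries no hydrogen: free hydroxyls at C5 and C7, methoxy groups at C6 and C8. Ring C bears a 3-methoxy group and ring B is 2',4',5'-trimethoxylated.
- There is no stereocentre and the C2–C1' axis rotates freely, so the task is regiochemistry and telling eight oxygens apart.
- Two oxygens must end as OH beside six methyl ethers. A late selective demethylation at C7, between the 6- and 8-methoxy groups, cannot be relied on, so O5 and O7 must travel under a group that leaves without touching methyl ethers.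
- Ring A needs five oxygens in a fixed order around one acyl carbon, and the C2–C1' bond joins two carbons that each have an oxygen-bearing neighbour.
- Fragile points: an unsubstituted chromone C2 opens with hard nucleophiles; benzyl ethers, especially the one peri to the carbonyl, are sensitive to strong acids; a 2-halochromone is a vinylogous acyl halide.
- The enabling feature: O3 on C3 and O2' on C2' lie on either side of the C2–C1' bond. One CH2 between them gives the chain C2–C3–O–CH2–O–C2'–C1', so the bond can be closed as the last bond of a seven-membered 1,3-dioxepine, and the two tether oxygens are the ones that end as 3-OMe and 2'-OMe.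

## Retrosynthesis

**19 from 18.** The two O–benzyl bonds at O5 and O7 are the last to be cut. Hydrogenolysis separates these two oxygens from the six methyl ethers without any selective demethylation. The forward step must spare the tetrasubstituted C2=C3 bond.

**18 from 17 from 16.** The methyl carbons on O3 and O2' are removed to give diol 17, and the two oxygens are then joined through one carbon as the cyclic formaldehyde acetal 16. Cutting C2–C1' directly in 18 would demand an intermolecular coupling with a preformed ring B organometallic. The bridge turns that bond formation into a ring closure, and the bridge carbon is an atom the route would otherwise spend as two methyl groups. Forward, acid must open the acetal without removing the benzyl ethers, and MeI must then find only the two freed hydroxyls.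

**16 from 15.** The C2–C1' bond is cut, giving bromide 15, in which ring B is a plain 3,4-dimethoxyphenyl ether with a free ortho C–H. Cutting a C–O bond of the dioxepine instead would leave the biaryl-type bond still to be made. This cut removes one ring and the only skeletal bond between the halves. Forward, palladium must insert at C2–Br, metalate C6 of the phenoxy ring and not C2, and close a seven-membered ring.

**15 from 13, and 13 from 9 and 12.** The C2–Br bond is cut first, then the O3–CH2 bond. Bromine is introduced after the acetal is in place and by deprotonation, because an electrophilic bromine source would attack ring B of 13, and because a capped 3-oxygen makes the bromide a stable vinylogous ester. The chloromethyl ether 12 comes from the O,S-acetal 11 of phenol 10. This leaves the 3-hydroxychromone 9 and a purchasable phenol.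

**9 from 7, and 7 from 4 and 5.** The C3–O bond is cut (epoxidation and rearrangement of the chromone), then O1–C2 and C2–C3, which arise from acetophenone 4 and the one-carbon unit 5 through enaminone 6. Carrying the 3-oxygen from an ω-oxygenated acetophenone would require a separate acylation of a pentaoxygenated ring. The forward steps ask only that a hindered methyl ketone condenses and that the epoxidation leaves the electron-rich ring A alone.

**4 from 3 from 2 from 1.** The two aryl C–OMe bonds are cut back to C–Br and then C–H, and the two benzyl ethers back to phloroacetophenone 1. The symmetry of 1 fixes the pattern: the hydroxyl that stays free is hydrogen-bonded to the ketone and later becomes O1. The only two free ring positions receive bromine, then methoxide.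

## Roads not taken

**Alternative 1:** The cut removes both bonds to the carbonyl carbon, C4a–C4 and C4–C3, with C4 coming from CO. Zerovalent palladium would insert into the C–I bond of 1,3,5-tris(benzyloxy)-2-iodo-4,6-dimethoxybenzene A2 and take up CO. The acylpalladium would then be captured by the enolate of 2-methoxy-1-(2,4,5-trimethoxyphenyl)ethan-1-one A3, giving the diketone 2-methoxy-1-[2,4,6-tris(benzyloxy)-3,5-dimethoxyphenyl]-3-(2,4,5-trimethoxyphenyl)propane-1,3-dione A1.
- Merits: three components meet in one step, the 3-methoxy group is present from the start, and either ortho benzyl group of A1 may be removed before cyclodehydration.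
- Weak points: the iodide of A2 sits between two benzyloxy groups on a pentaalkoxy ring, so oxidative addition and CO insertion occur at the most hindered, most electron-rich carbon. The enolate of A3 is a hindered α-alkoxy nucleophile. A1 is more acidic than A3, so it consumes base and can O-acylate. A2 still needs the same bromination and methoxylation chemistry.
- Comparison: this road is shorter and needs no C3 oxidation, no C2 halogenation and no bridge. The chosen plan offers in return a bond formation that is intramolecular, starts from an activated bromide and ends at an unhindered C–H.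

**Alternative 2:** The cut is C4–C4a. (2E)-3-[3-(Benzyloxy)-5-hydroxy-2,4-dimethoxyphenoxy]-2-methoxy-3-(2,4,5-trimethoxyphenyl)prop-2-enoic acid A5 would be activated with (CF3CO)2O and acylate the single free carbon of ring A, giving 7-(benzyloxy)-5-hydroxy-3,6,8-trimethoxy-2-(2,4,5-trimethoxyphenyl)-4H-chromen-4-one A4.
- Merits: only one ring A position is open, so the closure has no regiochemical choice, and the 5-OH is already free.
- Weak points: A5 is a tetrasubstituted push-pull enol ether whose E geometry must be set and kept. Acid can isomerise it, after which the acylium can attack ring B and give an indenone. The tetraoxygenated phenol needed for A5 has three differently protected oxygens and is harder to make than acetophenone 4.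
- Comparison: step count is similar, and regiocontrol of the ring-forming event is better than in the chosen plan, whose ring B has two ortho C–H bonds. The chosen plan relies on the steric and electronic bias between those two sites and on a much shorter access to its precursor.

**Alternative 3:** The cut is C2–C1' together with C2'–OMe. 4,5-Dimethoxybenzyne A8, released by CsF, would insert into the C2–OMe bond of 5,7-bis(benzyloxy)-2,3,6,8-tetramethoxy-4H-chromen-4-one A7 to give 5,7-bis(benzyloxy)-3,6,8-trimethoxy-2-(2,4,5-trimethoxyphenyl)-4H-chromen-4-one A6, which is identical with 18.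
- Merits: one operation forms the biaryl-type bond and places the 2'-methoxy group, and A8 is symmetric, so there is no regiochemical question.
- Weak points: insertion of an aryne into a vinylogous carbonate C–O bond has no close analogy; the methoxy oxygen is a poor initiating nucleophile. The electron-rich C2=C3 bond of A7 offers [2+2] and ene pathways, and fluoride can substitute at C2. A7 requires regioselective O-methylation of a 2-hydroxychromone/4-hydroxycoumarin tautomer pair.
- Comparison: on paper this is the shortest road and ends one step from the target without a bridge. The chosen plan is longer but built from steps with close analogy throughout.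

Key step: step 9

Remark: 19 has no stereocentre and the twisted dioxepine of 16 is taken as configurationally labile, so no stereocontrol is planned. Compounds 1, 5, 10, chloromethyl methyl sulfide and 1-bromo-2,4,5-trimethoxybenzene are taken as purchasable.

## Route

Step 1
Reactants: 1 2,4,6-trihydroxyacetophenone
Product: 2 1-[2,4-bis(benzyloxy)-6-hydroxyphenyl]ethan-1-one
Conditions: BnBr (2.1 equiv), K2CO3, DMF, rt
Reagents that add atoms: benzyl bromide, BrCc1ccccc1
Why: Williamson etherification; the para hydroxyl and one of the two equivalent ortho hydroxyls react, while the remaining ortho OH is hydrogen-bonded to the ketone and is the least nucleophilic, so the reaction should stop at the diether.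

Step 2
Reactants: 2 1-[2,4-bis(benzyloxy)-6-hydroxyphenyl]ethan-1-one
Product: 3 1-[2,4-bis(benzyloxy)-3,5-dibromo-6-hydroxyphenyl]ethan-1-one
Conditions: NBS (2.1 equiv), MeCN, 0 °C to rt, dark
Reagents that add atoms: N-bromosuccinimide, O=C1CCC(=O)N1Br
Why: Electrophilic aromatic bromination; C3 and C5 are the only free ring carbons and each lies between two oxygen donors, while the benzyl rings are unactivated and, without acid or light, the acetyl and benzylic CH2 groups should be spared.

Step 3
Reactants: 3 1-[2,4-bis(benzyloxy)-3,5-dibromo-6-hydroxyphenyl]ethan-1-one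
Product: 4 1-[2,4-bis(benzyloxy)-6-hydroxy-3,5-dimethoxyphenyl]ethan-1-one
Conditions: NaOMe (excess), CuBr (cat.), DMF–MeOH, 110 °C; aq. HCl work-up
Reagents that add atoms: sodium methoxide, [Na+].[O-]C
Why: Ullmann-type copper-catalysed exchange of aryl bromide for methoxide, the standard way to turn bromophenols bearing a carbonyl group into methoxyphenols; benzyl ethers and the ketone are stable to methoxide and the phenol returns on acidification.

Step 4
Reactants: 4 1-[2,4-bis(benzyloxy)-6-hydroxy-3,5-dimethoxyphenyl]ethan-1-one; 5 N,N-dimethylformamide dimethyl acetal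
Product: 7 5,7-bis(benzyloxy)-6,8-dimethoxy-4H-chromen-4-one, via enaminone 6 (not isolated)
Conditions: 5 (3 equiv), toluene, 100 °C; evaporate; conc. HCl, CH2Cl2, 40 °C
Reagents that add atoms: none
Why: Enaminone route to chromones; the methyl ketone condenses with the amide acetal, and acid then promotes addition of the phenol to the β-carbon and loss of dimethylamine, which closes ring C with C2 supplied by 5.

Step 5
Reactants: 7 5,7-bis(benzyloxy)-6,8-dimethoxy-4H-chromen-4-one
Product: 9 5,7-bis(benzyloxy)-3-hydroxy-6,8-dimethoxy-4H-chromen-4-one, via epoxide 8 (not isolated)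
Conditions: DMDO, acetone–CH2Cl2, 0 °C; evaporate; TsOH·H2O (cat.), CH2Cl2, rt
Reagents that add atoms: dimethyldioxirane, CC1(C)OO1
Why: Neutral electrophilic epoxidation of the chromone C2=C3 bond, then acid opening of the epoxide at C2 (oxocarbenium ion) and loss of H3 give the 3-hydroxychromone; the racemic epoxide loses both stereocentres here, and the hexasubstituted ring A has no position open to oxidation.

Step 6
Reactants: 10 3,4-dimethoxyphenol
Product: 11 1,2-dimethoxy-4-[(methylsulfanyl)methoxy]benzene
Conditions: NaH, DMF, 0 °C; ClCH2SMe, NaI (cat.), 0 °C to rt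
Reagents that add atoms: chloromethyl methyl sulfide, CSCCl
Why: Williamson alkylation of the sodium phenoxide with an α-chloro sulfide gives the O,S-acetal, the stable storage form of the aryloxymethyl group.

Step 7
Reactants: 9 5,7-bis(benzyloxy)-3-hydroxy-6,8-dimethoxy-4H-chromen-4-one; 11 1,2-dimethoxy-4-[(methylsulfanyl)methoxy]benzene
Product: 13 5,7-bis(benzyloxy)-3-[(3,4-dimethoxyphenoxy)methoxy]-6,8-dimethoxy-4H-chromen-4-one, via chloromethyl ether 12 (not isolated)
Conditions: 11, SO2Cl2 (1.0 equiv), CH2Cl2, −78 to 0 °C; evaporate; then 9, iPr2NEt, CH2Cl2, 0 °C to rt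
Reagents that add atoms: none
Why: Chlorinolysis of the O,S-acetal with sulfuryl chloride gives the α-chloro ether, which reacts at sulfur far faster than at the arene at low temperature; this ether O-alkylates the acidic enolic 3-OH as a chloromethyl ether does in a MOM protection, and the hindered amine base cannot add to C2.

Step 8
Reactants: 13 5,7-bis(benzyloxy)-3-[(3,4-dimethoxyphenoxy)methoxy]-6,8-dimethoxy-4H-chromen-4-one
Product: 15 5,7-bis(benzyloxy)-2-bromo-3-[(3,4-dimethoxyphenoxy)methoxy]-6,8-dimethoxy-4H-chromen-4-one, via 2-lithiochromone 14 (not isolated)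
Conditions: lithium 2,2,6,6-tetramethylpiperidide (1.2 equiv), THF, −78 °C; BrCl2CCCl2Br, −78 °C to rt
Reagents that add atoms: 1,2-dibromo-1,1,2,2-tetrachloroethane, BrC(Cl)(Cl)C(Cl)(Cl)Br
Why: Directed deprotonation; C2–H is the most acidic C–H (vinylic, next to the ring oxygen and to the coordinating acetal oxygen) and a hindered amide base removes it without adding to the carbonyl; the lithio species then takes bromine from a positive-bromine donor that does not brominate the electron-rich ring B.

Step 9
Reactants: 15 5,7-bis(benzyloxy)-2-bromo-3-[(3,4-dimethoxyphenoxy)methoxy]-6,8-dimethoxy-4H-chromen-4-one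
Product: 16 3,2'-O,O'-methylene-bridged 5,7-bis(benzyloxy)-6,8,4',5'-tetramethoxyflavone (chromone O3 and ring B O2' joined by one CH2; fused seven-membered 1,3-dioxepine)
Conditions: Pd(OAc)2 (10 mol%), PCy3·HBF4 (20 mol%), PivOH (30 mol%), K2CO3 (2 equiv), DMA, 110 °C
Reagents that add atoms: none
Why: Zerovalent palladium, formed from Pd(OAc)2 and PCy3, should insert quickly into the C2–Br bond of the vinylogous acyl bromide and give an electron-poor chromon-2-yl complex of divalent palladium. After exchange of bromide for pivalate, the acetal holds ring B beside the metal and concerted metalation–deprotonation at the ortho C–H gives an eight-membered diorganopalladium ring. Reductive elimination forms C2–C1' and contracts this palladacycle to the seven-membered 1,3-dioxepine, so the ring closes by C–C reductive elimination and not by a polar exo or endo attack. The closest known reaction type is the palladium-catalysed intramolecular direct arylation of tethered aryl halides across ether, ester, amide and acetal links to six- and seven-membered bridged biaryls, together with cross-coupling of 2-halochromones. No stereocentre is formed. The step needs site selectivity on ring B: C6 of the phenoxy ring is flanked by hydrogen and lies para to a methoxy group, whereas C2 sits between the tether oxygen and a methoxy group, so the electrophilic metal should choose C6 and give the 2',4',5' pattern. It also needs the C–H metalation to outrun hydrodebromination and substitution at C2, which the intramolecular setting, a dry poorly nucleophilic base and the pivalate shuttle should secure. The benzyl C–H bonds cannot reach C2.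

Step 10
Reactants: 16 3,2'-O,O'-methylene-bridged 5,7-bis(benzyloxy)-6,8,4',5'-tetramethoxyflavone
Product: 17 5,7-bis(benzyloxy)-3-hydroxy-2-(2-hydroxy-4,5-dimethoxyphenyl)-6,8-dimethoxy-4H-chromen-4-one
Conditions: conc. HCl, MeOH–THF (3:1), 55 °C
Reagents that add atoms: none
Why: Acid-catalysed transacetalisation; the acidic 3-oxychromone leaves from the protonated acetal, methanol traps the aryloxymethyl cation, and the resulting aryl methoxymethyl ether is cleaved the same way, so the bridge carbon leaves as dimethoxymethane; aryl benzyl ethers should tolerate methanolic HCl at this temperature.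

Step 11
Reactants: 17 5,7-bis(benzyloxy)-3-hydroxy-2-(2-hydroxy-4,5-dimethoxyphenyl)-6,8-dimethoxy-4H-chromen-4-one
Product: 18 5,7-bis(benzyloxy)-3,6,8-trimethoxy-2-(2,4,5-trimethoxyphenyl)-4H-chromen-4-one
Conditions: MeI (3 equiv), K2CO3, DMF, rt
Reagents that add atoms: iodomethane, CI
Why: Williamson methylation of the enolic 3-OH and the phenolic 2'-OH, the only free hydroxyls in 17.

Step 12
Reactants: 18 5,7-bis(benzyloxy)-3,6,8-trimethoxy-2-(2,4,5-trimethoxyphenyl)-4H-chromen-4-one
Product: 19 5,7-dihydroxy-3,6,8-trimethoxy-2-(2,4,5-trimethoxyphenyl)-4H-chromen-4-one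
Conditions: H2 (1 atm), 10% Pd/C, EtOAc–MeOH, rt
Reagents that add atoms: none
Why: Hydrogenolysis of the two aryl benzyl ethers; methyl ethers are inert and the tetrasubstituted, conjugated C2=C3 bond of a flavone is not reduced under these mild conditions.

## Compound list

1 | 2,4,6-trihydroxyacetophenone | CC(=O)c1c(O)cc(O)cc1O | starting material
2 | 1-[2,4-bis(benzyloxy)-6-hydroxyphenyl]ethan-1-one | CC(=O)c1c(O)cc(OCc2ccccc2)cc1OCc1ccccc1 | intermediate
3 | 1-[2,4-bis(benzyloxy)-3,5-dibromo-6-hydroxyphenyl]ethan-1-one | CC(=O)c1c(O)c(Br)c(OCc2ccccc2)c(Br)c1OCc1ccccc1 | intermediate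
4 | 1-[2,4-bis(benzyloxy)-6-hydroxy-3,5-dimethoxyphenyl]ethan-1-one | CC(=O)c1c(O)c(OC)c(OCc2ccccc2)c(OC)c1OCc1ccccc1 | intermediate
5 | N,N-dimethylformamide dimethyl acetal | COC(OC)N(C)C | starting material
6 | (2E)-1-[2,4-bis(benzyloxy)-6-hydroxy-3,5-dimethoxyphenyl]-3-(dimethylamino)prop-2-en-1-one | CN(C)/C=C/C(=O)c1c(O)c(OC)c(OCc2ccccc2)c(OC)c1OCc1ccccc1 | intermediate (not isolated)
7 | 5,7-bis(benzyloxy)-6,8-dimethoxy-4H-chromen-4-one | O=c1ccoc2c(OC)c(OCc3ccccc3)c(OC)c(OCc3ccccc3)c12 | intermediate
8 | 5,7-bis(benzyloxy)-6,8-dimethoxy-2,3-epoxy-2,3-dihydro-4H-chromen-4-one (racemic, cis-fused; one enantiomer drawn) | O=C1[C@@H]2O[C@@H]2Oc2c(OC)c(OCc3ccccc3)c(OC)c(OCc3ccccc3)c12 | intermediate (not isolated)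
9 | 5,7-bis(benzyloxy)-3-hydroxy-6,8-dimethoxy-4H-chromen-4-one | O=c1c(O)coc2c(OC)c(OCc3ccccc3)c(OC)c(OCc3ccccc3)c12 | intermediate
10 | 3,4-dimethoxyphenol | COc1ccc(O)cc1OC | starting material
11 | 1,2-dimethoxy-4-[(methylsulfanyl)methoxy]benzene | COc1ccc(OCSC)cc1OC | intermediate
12 | 4-(chloromethoxy)-1,2-dimethoxybenzene | COc1ccc(OCCl)cc1OC | intermediate (not isolated)
13 | 5,7-bis(benzyloxy)-3-[(3,4-dimethoxyphenoxy)methoxy]-6,8-dimethoxy-4H-chromen-4-one | COc1ccc(OCOc2coc3c(OC)c(OCc4ccccc4)c(OC)c(OCc4ccccc4)c3c2=O)cc1OC | intermediate
14 | [5,7-bis(benzyloxy)-3-[(3,4-dimethoxyphenoxy)methoxy]-6,8-dimethoxy-4-oxo-4H-chromen-2-yl]lithium | [Li]c1oc2c(OC)c(OCc3ccccc3)c(OC)c(OCc3ccccc3)c2c(=O)c1OCOc1ccc(OC)c(OC)c1 | intermediate (not isolated)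
15 | 5,7-bis(benzyloxy)-2-bromo-3-[(3,4-dimethoxyphenoxy)methoxy]-6,8-dimethoxy-4H-chromen-4-one | Brc1oc2c(OC)c(OCc3ccccc3)c(OC)c(OCc3ccccc3)c2c(=O)c1OCOc1ccc(OC)c(OC)c1 | intermediate
16 | 3,2'-O,O'-methylene-bridged 5,7-bis(benzyloxy)-6,8,4',5'-tetramethoxyflavone (fused 1,3-dioxepine) | COc1cc2c(cc1OC)-c1oc3c(OC)c(OCc4ccccc4)c(OC)c(OCc4ccccc4)c3c(=O)c1OCO2 | intermediate
17 | 5,7-bis(benzyloxy)-3-hydroxy-2-(2-hydroxy-4,5-dimethoxyphenyl)-6,8-dimethoxy-4H-chromen-4-one | COc1cc(O)c(-c2oc3c(OC)c(OCc4ccccc4)c(OC)c(OCc4ccccc4)c3c(=O)c2O)cc1OC | intermediate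
18 | 5,7-bis(benzyloxy)-3,6,8-trimethoxy-2-(2,4,5-trimethoxyphenyl)-4H-chromen-4-one | COc1cc(OC)c(-c2oc3c(OC)c(OCc4ccccc4)c(OC)c(OCc4ccccc4)c3c(=O)c2OC)cc1OC | intermediate
19 | 5,7-dihydroxy-3,6,8-trimethoxy-2-(2,4,5-trimethoxyphenyl)-4H-chromen-4-one | COc1cc(OC)c(-c2oc3c(OC)c(O)c(OC)c(O)c3c(=O)c2OC)cc1OC | target

## Step count and uncertain steps

Total: 12 steps. Longest linear sequence: 11 steps, from 1 to 19 through steps 1–5 and 7–12; step 6 prepares the side arm 11.

**Step 9 (key step).** The bromide may be lost by hydrodebromination or by carboxylate or carbonate substitution at the vinylogous acyl carbon before the slow eight-membered palladacycle forms. Palladation may also occur at the ring B carbon between the two oxygens. The fallback keeps the C2–C1' disconnection but makes the bond intermolecularly.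
- It sets out from 9. Methylation with MeI and K2CO3 gives 5,7-bis(benzyloxy)-3,6,8-trimethoxy-4H-chromen-4-one F1.
- Zincation of F1 at C2, its only ring C position, with TMPZnCl·LiCl in THF gives chloro[5,7-bis(benzyloxy)-3,6,8-trimethoxy-4-oxo-4H-chromen-2-yl]zinc F2.
- Negishi coupling of F2 with 1-bromo-2,4,5-trimethoxybenzene (Pd(OAc)2, SPhos) comes back to the route at 18. The price is the tether and the use of phenol 10 as the ring B source.

**Step 8.** The amide base may add to C2 or C4 of the chromone, or the 2-lithio species may decompose before bromine transfer. The fallback is electrophilic substitution of the free enol.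
- It sets out from 9. NBS in CH2Cl2 at 0 °C should brominate the carbon ortho to the enolic hydroxyl, as in 3-hydroxy-4-pyranones, since ring A offers no free position. This gives 5,7-bis(benzyloxy)-2-bromo-3-hydroxy-6,8-dimethoxy-4H-chromen-4-one F3.
- O-alkylation of F3 with chloromethyl ether 12 and iPr2NEt comes back to the route at 15.

**Step 7.** Ring chlorination of the electron-rich dimethoxyphenyl group by sulfuryl chloride or methanesulfenyl chloride, or self-condensation of the aryloxymethyl chloride, may consume 12 before it meets 9. The fallback inverts the roles of the partners.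
- It sets out from 9. NaH and ClCH2SMe give 5,7-bis(benzyloxy)-6,8-dimethoxy-3-[(methylsulfanyl)methoxy]-4H-chromen-4-one F4.
- SO2Cl2 converts F4 into 5,7-bis(benzyloxy)-3-(chloromethoxy)-6,8-dimethoxy-4H-chromen-4-one F5, a chloromethyl ether with no free electron-rich arene position.
- F5 alkylates the sodium salt of phenol 10 (NaH, THF, 0 °C) and comes back to the route at 13.

**Step 3.** Hydrodebromination may compete with C–O bond formation, and the exchange may stall after the first bromide, because the substrate reacts as an electron-rich phenoxide at doubly flanked carbons. The fallback masks the phenol so that the exchange runs on a neutral ring.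
- It sets out from 3. Benzylation of the chelated hydroxyl (BnBr, K2CO3, DMF, 60 °C) gives 1-[2,4,6-tris(benzyloxy)-3,5-dibromophenyl]ethan-1-one F6.
- NaOMe and CuBr in DMF–MeOH convert F6 into 1-[2,4,6-tris(benzyloxy)-3,5-dimethoxyphenyl]ethan-1-one F7.
- MgBr2·OEt2 in toluene removes one of the two equivalent benzyl groups ortho to the ketone through chelation and comes back to the route at 4.

## Further compounds

F1 | step 9 | 5,7-bis(benzyloxy)-3,6,8-trimethoxy-4H-chromen-4-one | COc1coc2c(OC)c(OCc3ccccc3)c(OC)c(OCc3ccccc3)c2c1=O
F2 | step 9 | chloro[5,7-bis(benzyloxy)-3,6,8-trimethoxy-4-oxo-4H-chromen-2-yl]zinc | COc1c([Zn]Cl)oc2c(OC)c(OCc3ccccc3)c(OC)c(OCc3ccccc3)c2c1=O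
F3 | step 8 | 5,7-bis(benzyloxy)-2-bromo-3-hydroxy-6,8-dimethoxy-4H-chromen-4-one | O=c1c(O)c(Br)oc2c(OC)c(OCc3ccccc3)c(OC)c(OCc3ccccc3)c12
F4 | step 7 | 5,7-bis(benzyloxy)-6,8-dimethoxy-3-[(methylsulfanyl)methoxy]-4H-chromen-4-one | CSCOc1coc2c(OC)c(OCc3ccccc3)c(OC)c(OCc3ccccc3)c2c1=O
F5 | step 7 | 5,7-bis(benzyloxy)-3-(chloromethoxy)-6,8-dimethoxy-4H-chromen-4-one | ClCOc1coc2c(OC)c(OCc3ccccc3)c(OC)c(OCc3ccccc3)c2c1=O
F6 | step 3 | 1-[2,4,6-tris(benzyloxy)-3,5-dibromophenyl]ethan-1-one | CC(=O)c1c(OCc2ccccc2)c(Br)c(OCc2ccccc2)c(Br)c1OCc1ccccc1
F7 | step 3 | 1-[2,4,6-tris(benzyloxy)-3,5-dimethoxyphenyl]ethan-1-one | CC(=O)c1c(OCc2ccccc2)c(OC)c(OCc2ccccc2)c(OC)c1OCc1ccccc1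
A1 | alternative 1 | 2-methoxy-1-[2,4,6-tris(benzyloxy)-3,5-dimethoxyphenyl]-3-(2,4,5-trimethoxyphenyl)propane-1,3-dione (racemic) | COC(C(=O)c1c(OCc2ccccc2)c(OC)c(OCc2ccccc2)c(OC)c1OCc1ccccc1)C(=O)c1cc(OC)c(OC)cc1OC
A2 | alternative 1 | 1,3,5-tris(benzyloxy)-2-iodo-4,6-dimethoxybenzene | Ic1c(OCc2ccccc2)c(OC)c(OCc2ccccc2)c(OC)c1OCc1ccccc1
A3 | alternative 1 | 2-methoxy-1-(2,4,5-trimethoxyphenyl)ethan-1-one | COCC(=O)c1cc(OC)c(OC)cc1OC
A4 | alternative 2 | 7-(benzyloxy)-5-hydroxy-3,6,8-trimethoxy-2-(2,4,5-trimethoxyphenyl)-4H-chromen-4-one | COc1cc(OC)c(-c2oc3c(OC)c(OCc4ccccc4)c(OC)c(O)c3c(=O)c2OC)cc1OC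
A5 | alternative 2 | (2E)-3-[3-(benzyloxy)-5-hydroxy-2,4-dimethoxyphenoxy]-2-methoxy-3-(2,4,5-trimethoxyphenyl)prop-2-enoic acid | OC(=O)/C(OC)=C(\Oc1cc(O)c(OC)c(OCc2ccccc2)c1OC)c1cc(OC)c(OC)cc1OC
A6 | alternative 3 | 5,7-bis(benzyloxy)-3,6,8-trimethoxy-2-(2,4,5-trimethoxyphenyl)-4H-chromen-4-one | COc1cc(OC)c(-c2oc3c(OC)c(OCc4ccccc4)c(OC)c(OCc4ccccc4)c3c(=O)c2OC)cc1OC
A7 | alternative 3 | 5,7-bis(benzyloxy)-2,3,6,8-tetramethoxy-4H-chromen-4-one | COc1oc2c(OC)c(OCc3ccccc3)c(OC)c(OCc3ccccc3)c2c(=O)c1OC
A8 | alternative 3 | 4,5-dimethoxybenzyne | COC1=CC#CC=C1OC
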